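The retrosynthesis removes the MOM group on O5 last; before that it cuts the C4–O bond of ring A and the C4'–O bond of ring B together, because C4 (between the C3 and C5 oxygens) and C4' (between the C3' and C5' methoxy groups) are the only aryl C–H sites flanked by two ring oxygens.
The C9 and C9' methyls go back to a 1,4-diol and this to a trans-3,4-dibenzyl-5-menthyloxybutyrolactone, which is cut at C7–C8 (dithiane anion conjugate addition) and at C8'–C7' (enolate benzylation).
Forward, the ring A dithiane (two steps), the furanone and the ring B benzyl bromide are joined in one three-component step; desulfurisation, LiAlH4, mesylation and hydride displacement give the dimethylbutane.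
Twofold ortho-lithiation/borylation/oxidation and MOM removal finish the route; the chain is complete before the central ring oxygens are added, and no ring is formed at any stage.
C8 and C8' (both R) are relayed from the (5R) acetal carbon of the l-menthol-derived furanone, by addition anti to the menthyloxy group and alkylation trans to the new substituent; LiAlH4 excises the auxiliary and its acetal carbon ends as the C9 methyl.

Key step: step 8

Remark on the chemistry: lignan numbering is used (ring A = C1–C6 with 3-OMe, 4-OH, 5-OH; ring B = C1'–C6' with 3',5'-OMe, 4'-OH; chain C7–C8(C9)–C8'(C9')–C7'). Compounds 1, 4 and 5 are assumed to be purchasable.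

Route

Step 1
Reactants: 1 3-hydroxy-5-methoxybenzaldehyde
Product: 2 3-(1,3-dithian-2-yl)-5-methoxyphenol
Conditions: HS(CH2)3SH, BF3·OEt2 (cat.), CH2Cl2, 0 °C → rt
Reagents that add atoms: propane-1,3-dithiol, SCCCS
Why: Lewis-acid-catalysed dithioacetalisation of an aromatic aldehyde tolerates the free phenol, and running it before MOM protection keeps the acid-labile acetal away from BF3.

Step 2
Reactants: 2 3-(1,3-dithian-2-yl)-5-methoxyphenol
Product: 3 2-[3-methoxy-5-(methoxymethoxy)phenyl]-1,3-dithiane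
Conditions: MOMCl, iPr2NEt, CH2Cl2, 0 °C → rt
Reagents that add atoms: chloromethyl methyl ether, COCCl
Why: Williamson-type O-alkylation of the phenol with MOMCl and an amine base should leave the dithiane untouched and installs the group that later both protects O5 and directs metalation on ring A.

Step 3
Reactants: 3 2-[3-methoxy-5-(methoxymethoxy)phenyl]-1,3-dithiane; 4 (5R)-5-[(1R,2S,5R)-menthyloxy]furan-2(5H)-one; 5 3,5-dimethoxybenzyl bromide
Product: 8 (3R,4R,5R)-3-(3,5-dimethoxybenzyl)-4-{2-[3-methoxy-5-(methoxymethoxy)phenyl]-1,3-dithian-2-yl}-5-[(1R,2S,5R)-menthyloxy]dihydrofuran-2(3H)-one, via lithiated dithiane 6 (not isolated), via lithium lactone enolate 7 (not isolated)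
Conditions: n-BuLi (1.0 equiv), THF, −78 → −30 °C; 4, −78 °C; then 5, TMEDA, −78 °C → rt
Reagents that add atoms: none
Why: In this tandem Michael addition–enolate alkylation of a γ-alkoxybutenolide the soft 2-aryl-2-lithio-1,3-dithiane should add 1,4 anti to the C5 menthyloxy group (setting lactone C4, the future C8), and the lithium enolate should be benzylated by 5 trans to the bulky dithianyl group (setting lactone C3, the future C8'), so both stereocentres derive from the acetal carbon of 4.

Step 4
Reactants: 8 (3R,4R,5R)-3-(3,5-dimethoxybenzyl)-4-{2-[3-methoxy-5-(methoxymethoxy)phenyl]-1,3-dithian-2-yl}-5-[(1R,2S,5R)-menthyloxy]dihydrofuran-2(3H)-one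
Product: 9 (3R,4R,5R)-3-(3,5-dimethoxybenzyl)-4-[3-methoxy-5-(methoxymethoxy)benzyl]-5-[(1R,2S,5R)-menthyloxy]dihydrofuran-2(3H)-one
Conditions: Raney Ni (W-2, excess), EtOH/THF, reflux
Reagents that add atoms: none
Why: Raney nickel hydrogenolysis of the two benzylic C–S bonds (Mozingo reduction) should turn the dithiane carbon into the C7 methylene without touching the lactone acetal, the aryl ethers or the MOM group.

Step 5
Reactants: 9 (3R,4R,5R)-3-(3,5-dimethoxybenzyl)-4-[3-methoxy-5-(methoxymethoxy)benzyl]-5-[(1R,2S,5R)-menthyloxy]dihydrofuran-2(3H)-one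
Product: 10 (2R,3R)-2-(3,5-dimethoxybenzyl)-3-[3-methoxy-5-(methoxymethoxy)benzyl]butane-1,4-diol
Conditions: LiAlH4, THF, 0 °C → rt
Reagents that add atoms: none
Why: Hydride reduction of the lactone carbonyl opens the ring to a hemiacetal alkoxide that expels menthoxide, and the unmasked aldehyde is reduced faster than it can enolise, so the 1,4-diol should form with both stereocentres intact and the auxiliary released.

Step 6
Reactants: 10 (2R,3R)-2-(3,5-dimethoxybenzyl)-3-[3-methoxy-5-(methoxymethoxy)benzyl]butane-1,4-diol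
Product: 11 (2R,3R)-2-(3,5-dimethoxybenzyl)-3-[3-methoxy-5-(methoxymethoxy)benzyl]butane-1,4-diyl dimethanesulfonate
Conditions: MsCl (excess), Et3N, CH2Cl2, 0 °C
Reagents that add atoms: methanesulfonyl chloride, CS(=O)(=O)Cl
Why: Sulfene-mediated mesylation of primary alcohols is fast at 0 °C, and excess reagent should sulfonylate both hydroxyls before a monomesylate can cyclise to a tetrahydrofuran.

Step 7
Reactants: 11 (2R,3R)-2-(3,5-dimethoxybenzyl)-3-[3-methoxy-5-(methoxymethoxy)benzyl]butane-1,4-diyl dimethanesulfonate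
Product: 12 (2R,3R)-1-(3,5-dimethoxyphenyl)-4-[3-methoxy-5-(methoxymethoxy)phenyl]-2,3-dimethylbutane
Conditions: LiBHEt3 (excess), THF, 0 °C → rt
Reagents that add atoms: none
Why: LiBHEt3 displaces primary sulfonates by SN2 hydride transfer, which should convert both CH2OMs groups into the C9 and C9' methyls while the stereocentres, β to the reacting carbons, stay untouched.

Step 8
Reactants: 12 (2R,3R)-1-(3,5-dimethoxyphenyl)-4-[3-methoxy-5-(methoxymethoxy)phenyl]-2,3-dimethylbutane
Product: 15 2-methoxy-4-[(2R,3R)-4-(4-hydroxy-3,5-dimethoxyphenyl)-2,3-dimethylbutyl]-6-(methoxymethoxy)phenol, via bis(aryllithium) 13 (not isolated), via bis(dimethyl boronate) 14 (not isolated)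
Conditions: n-BuLi (excess), TMEDA, THF, 0 °C; B(OMe)3, −78 °C → rt; AcOH, 30% aq. H2O2, 0 °C → rt
Reagents that add atoms: hydrogen peroxide, OO
Why: n-BuLi/TMEDA is held by the two ether oxygens that flank C4 of ring A (C3-OMe and C5-OCH2OMe) and C4' of ring B (C3'-OMe and C5'-OMe) and removes these two protons by directed ortho-metalation to give bis(aryllithium) 13; both C–Li bonds are trapped by B(OMe)3 with loss of methoxide (completed by AcOH) to give bis(dimethyl boronate) 14, and hydroperoxide then adds to each boron and triggers 1,2-migration of the aryl group from boron to oxygen, so the C4–O and C4'–O bonds form ipso to the former C–B bonds and hydrolysis of the borate esters frees the two phenols. The closest known reaction type is lithiation of 5-alkylresorcinol dialkyl ethers between the two oxygens followed by borate–peroxide oxidation to 2,6-dialkoxyphenols. No ring is closed and no stereocentre is created; C8 and C8' are remote and non-acidic and should stay untouched. The selectivity needed is C4 and C4' over C2, C6, C2', C6' and the benzylic C7 and C7' methylenes, and the substrate secures it because only C4 and C4' lie between two coordinating oxygens, whereas every other ring C–H has one oxygen and one alkyl neighbour and the benzylic C–H bonds of these electron-rich rings are far less acidic towards n-BuLi under these conditions. Excess base should carry both rings to full metalation, and AcOH-buffered peroxide at 0 °C should spare the MOM ether and limit over-oxidation of the electron-rich phenols.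

Step 9
Reactants: 15 2-methoxy-4-[(2R,3R)-4-(4-hydroxy-3,5-dimethoxyphenyl)-2,3-dimethylbutyl]-6-(methoxymethoxy)phenol
Product: 16 sauriol B, 5-[(2R,3R)-4-(4-hydroxy-3,5-dimethoxyphenyl)-2,3-dimethylbutyl]-3-methoxybenzene-1,2-diol
Conditions: HCl (2 M), MeOH, 40 °C, argon
Reagents that add atoms: none
Why: Acid-catalysed acetal exchange (methanolysis) should remove the MOM ether as dimethoxymethane while the aryl methyl ethers and the stereocentres are inert, and the acidic, oxygen-free medium protects the liberated catechol from autoxidation.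

Compound list

1 | 3-hydroxy-5-methoxybenzaldehyde | COc1cc(C=O)cc(O)c1 | starting material
2 | 3-(1,3-dithian-2-yl)-5-methoxyphenol | COc1cc(O)cc(c1)C1SCCCS1 | intermediate
3 | 2-[3-methoxy-5-(methoxymethoxy)phenyl]-1,3-dithiane | COCOc1cc(OC)cc(c1)C1SCCCS1 | intermediate
4 | (5R)-5-[(1R,2S,5R)-menthyloxy]furan-2(5H)-one | CC(C)[C@@H]1CC[C@@H](C)C[C@H]1O[C@@H]1OC(=O)C=C1 | starting material
5 | 3,5-dimethoxybenzyl bromide | COc1cc(CBr)cc(OC)c1 | starting material
6 | 2-lithio-2-[3-methoxy-5-(methoxymethoxy)phenyl]-1,3-dithiane (lithiated dithiane) | [Li]C1(SCCCS1)c1cc(OC)cc(OCOC)c1 | intermediate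
7 | lithium enolate of (4R,5R)-4-{2-[3-methoxy-5-(methoxymethoxy)phenyl]-1,3-dithian-2-yl}-5-[(1R,2S,5R)-menthyloxy]dihydrofuran-2(3H)-one (lithium lactone enolate) | CC(C)[C@@H]1CC[C@@H](C)C[C@H]1O[C@@H]2OC(O[Li])=C[C@H]2C3(SCCCS3)c4cc(OC)cc(OCOC)c4 | intermediate
8 | (3R,4R,5R)-3-(3,5-dimethoxybenzyl)-4-{2-[3-methoxy-5-(methoxymethoxy)phenyl]-1,3-dithian-2-yl}-5-[(1R,2S,5R)-menthyloxy]dihydrofuran-2(3H)-one | CC(C)[C@@H]1CC[C@@H](C)C[C@H]1O[C@@H]2OC(=O)[C@H](Cc3cc(OC)cc(OC)c3)[C@H]2C4(SCCCS4)c5cc(OC)cc(OCOC)c5 | intermediate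
9 | (3R,4R,5R)-3-(3,5-dimethoxybenzyl)-4-[3-methoxy-5-(methoxymethoxy)benzyl]-5-[(1R,2S,5R)-menthyloxy]dihydrofuran-2(3H)-one | CC(C)[C@@H]1CC[C@@H](C)C[C@H]1O[C@@H]2OC(=O)[C@H](Cc3cc(OC)cc(OC)c3)[C@H]2Cc4cc(OC)cc(OCOC)c4 | intermediate
10 | (2R,3R)-2-(3,5-dimethoxybenzyl)-3-[3-methoxy-5-(methoxymethoxy)benzyl]butane-1,4-diol | COc1cc(C[C@@H](CO)[C@H](CO)Cc2cc(OC)cc(OC)c2)cc(OCOC)c1 | intermediate
11 | (2R,3R)-2-(3,5-dimethoxybenzyl)-3-[3-methoxy-5-(methoxymethoxy)benzyl]butane-1,4-diyl dimethanesulfonate | COc1cc(C[C@@H](COS(C)(=O)=O)[C@H](COS(C)(=O)=O)Cc2cc(OC)cc(OC)c2)cc(OCOC)c1 | intermediate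
12 | (2R,3R)-1-(3,5-dimethoxyphenyl)-4-[3-methoxy-5-(methoxymethoxy)phenyl]-2,3-dimethylbutane | COc1cc(C[C@@H](C)[C@H](C)Cc2cc(OC)cc(OC)c2)cc(OCOC)c1 | intermediate
13 | 4,4'-dilithio derivative of 12, lithium at C4 of ring A and C4' of ring B (bis(aryllithium)) | COc1cc(C[C@@H](C)[C@H](C)Cc2cc(OC)c([Li])c(OC)c2)cc(OCOC)c1[Li] | intermediate
14 | 4,4'-bis(dimethoxyboryl) derivative of 12 (bis(dimethyl boronate)) | COc1cc(C[C@@H](C)[C@H](C)Cc2cc(OC)c(B(OC)OC)c(OC)c2)cc(OCOC)c1B(OC)OC | intermediate
15 | 2-methoxy-4-[(2R,3R)-4-(4-hydroxy-3,5-dimethoxyphenyl)-2,3-dimethylbutyl]-6-(methoxymethoxy)phenol | COc1cc(C[C@@H](C)[C@H](C)Cc2cc(OC)c(O)c(OC)c2)cc(OCOC)c1O | intermediate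
16 | sauriol B, 5-[(2R,3R)-4-(4-hydroxy-3,5-dimethoxyphenyl)-2,3-dimethylbutyl]-3-methoxybenzene-1,2-diol | COc1cc(C[C@@H](C)[C@H](C)Cc2cc(OC)c(O)c(OC)c2)cc(O)c1O | target

Step count

Total steps: 9. Longest linear sequence: 9 steps (1 → 16; compounds 4 and 5 enter as purchased materials in step 3).

Three steps most likely to fail

Risk 1, step 8 (key step): metalation may stop after one ring, leaving mono-hydroxylated material, or the electron-rich phenols may be over-oxidised by peroxide while borate is present. The fallback for step 8 sets out from 12 and changes the oxygenation from C–B/peroxide to C-formylation/Baeyer–Villiger. The bis(aryllithium) 13 is generated as before and quenched with DMF to give 4-[(2R,3R)-4-(4-formyl-3,5-dimethoxyphenyl)-2,3-dimethylbutyl]-2-methoxy-6-(methoxymethoxy)benzaldehyde F1. Dialdehyde F1 should be stable and separable from mono-formylated material, which can be resubmitted. Baeyer–Villiger oxidation of F1 with mCPBA (NaHCO3, CH2Cl2, 0 °C) should give 4-[(2R,3R)-4-(4-formyloxy-3,5-dimethoxyphenyl)-2,3-dimethylbutyl]-2-methoxy-6-(methoxymethoxy)phenyl formate F2, since the electron-rich aryl group migrates in preference to hydrogen. Methanolysis of F2 with K2CO3 in MeOH returns to the route at 15.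

Risk 2, step 3: C-benzylation of the hindered lithium enolate 7 may be slow or poorly trans-selective (proton transfer, cis/trans mixtures). The fallback for step 3 sets out from 3 and 4 and separates the two bond formations. Conjugate addition of 6 to 4 and quenching of enolate 7 with NH4Cl gives (4R,5R)-4-{2-[3-methoxy-5-(methoxymethoxy)phenyl]-1,3-dithian-2-yl}-5-[(1R,2S,5R)-menthyloxy]dihydrofuran-2(3H)-one F3. Raney Ni desulfurisation of F3 gives (4R,5R)-4-[3-methoxy-5-(methoxymethoxy)benzyl]-5-[(1R,2S,5R)-menthyloxy]dihydrofuran-2(3H)-one F4. Deprotonation of F4 with LiN(iPr)2 in THF at −78 °C gives the lithium enolate of (4R,5R)-4-[3-methoxy-5-(methoxymethoxy)benzyl]-5-[(1R,2S,5R)-menthyloxy]dihydrofuran-2(3H)-one F5. Enolate F5 is benzylated by 5 trans to the C4 benzyl group, the classical trans-selective alkylation of a β-benzyl-γ-butyrolactone, now free of the bulky dithiane. This returns to the route at 9 and bypasses 8.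

Risk 3, step 7: hydride may attack at sulfur and cleave the S–O bond, giving an alkoxide that displaces the neighbouring mesylate and closes a tetrahydrofuran, or the second β-branched mesylate may be reduced incompletely. The fallback for step 7 sets out from 11 and replaces the polar hydride displacement by a halide/radical reduction. Finkelstein exchange with NaI in refluxing acetone gives (2R,3R)-2-(3,5-dimethoxybenzyl)-1,4-diiodo-3-[3-methoxy-5-(methoxymethoxy)benzyl]butane F6. Radical dehalogenation of F6 with Bu3SnH and AIBN in toluene at 80 °C returns to the route at 12.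

Further compounds

F1 | step 8 | 4-[(2R,3R)-4-(4-formyl-3,5-dimethoxyphenyl)-2,3-dimethylbutyl]-2-methoxy-6-(methoxymethoxy)benzaldehyde | COc1cc(C[C@@H](C)[C@H](C)Cc2cc(OC)c(C=O)c(OC)c2)cc(OCOC)c1C=O
F2 | step 8 | 4-[(2R,3R)-4-(4-formyloxy-3,5-dimethoxyphenyl)-2,3-dimethylbutyl]-2-methoxy-6-(methoxymethoxy)phenyl formate | COc1cc(C[C@@H](C)[C@H](C)Cc2cc(OC)c(OC=O)c(OC)c2)cc(OCOC)c1OC=O
F3 | step 3 | (4R,5R)-4-{2-[3-methoxy-5-(methoxymethoxy)phenyl]-1,3-dithian-2-yl}-5-[(1R,2S,5R)-menthyloxy]dihydrofuran-2(3H)-one | CC(C)[C@@H]1CC[C@@H](C)C[C@H]1O[C@@H]2OC(=O)C[C@H]2C3(SCCCS3)c4cc(OC)cc(OCOC)c4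
F4 | step 3 | (4R,5R)-4-[3-methoxy-5-(methoxymethoxy)benzyl]-5-[(1R,2S,5R)-menthyloxy]dihydrofuran-2(3H)-one | CC(C)[C@@H]1CC[C@@H](C)C[C@H]1O[C@@H]2OC(=O)C[C@H]2Cc3cc(OC)cc(OCOC)c3
F5 | step 3 | lithium enolate of (4R,5R)-4-[3-methoxy-5-(methoxymethoxy)benzyl]-5-[(1R,2S,5R)-menthyloxy]dihydrofuran-2(3H)-one | CC(C)[C@@H]1CC[C@@H](C)C[C@H]1O[C@@H]2OC(O[Li])=C[C@H]2Cc3cc(OC)cc(OCOC)c3
F6 | step 7 | (2R,3R)-2-(3,5-dimethoxybenzyl)-1,4-diiodo-3-[3-methoxy-5-(methoxymethoxy)benzyl]butane | COc1cc(C[C@@H](CI)[C@H](CI)Cc2cc(OC)cc(OC)c2)cc(OCOC)c1
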